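**Retrosynthetic overview**
1. Target 10 ⇐ 8 by one-pot cleavage of both O-protecting groups (MOM on the dibromo ring, Me on the monobromo ring).
2. 8 ⇐ 2 + 3: disconnect the hindered diaryl ether C–O bond at the ring carbon flanked by O and Br. The carbanion comes from directed ortho-metalation of 2, the aryloxide from 3, and they are joined by a new Cu(I)→Cu(III) oxidative C–O ligand coupling (key step).
3. 2 ⇐ 3,4-dibromophenol 1 + MOMCl.
4. No ring is formed: both benzene rings and all three bromines are bought in place (1 and 3); only the ether link is built.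

Assumption: the target has no stereocentre or stereogenic axis (it is achiral), so "single enantiomer" is read as the single constitutional isomer shown.

**Route**

Step 1
Reactants: 1 3,4-dibromophenol
Product: 2 1,2-dibromo-4-(methoxymethoxy)benzene
Conditions: MOMCl (1.3 equiv), iPr2NEt (1.5 equiv), CH2Cl2, 0 °C to rt
Reagents that add atoms: chloromethyl methyl ether (MOMCl), COCCl
Why: Williamson-type O-alkylation of the phenol by the α-chloro ether is fast and clean, the C–Br bonds are untouched, and the MOM acetal both masks the OH and serves as the ortho-directing group for step 2.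

Step 2
Reactants: 2 1,2-dibromo-4-(methoxymethoxy)benzene, 3 5-bromo-2-methoxyphenol
Product: 8 1,2-dibromo-3-(5-bromo-2-methoxyphenoxy)-4-(methoxymethoxy)benzene, via aryllithium 4 (not isolated), via arylcopper 5 (not isolated), via lithium phenolate 6 (not isolated), via aryl(aryloxo)cuprate 7 (not isolated)
Conditions: 2, LDA (1.05 equiv), THF, −78 °C, 1 h; CuI·2LiCl (1.05 equiv), −78 °C; 6 (1.0 equiv, from 3 + LiHMDS, THF, 0 °C), −78 to −40 °C; chloranil (1.2 equiv), −78 to 0 °C; aq NH4Cl
Reagents that add atoms: none
Why: Proposed new method: deprotonative oxidative aryloxylation — LDA removes the only proton flanked by the OMOM director and a bromine (directed ortho-metalation, site fixed by the two acidifying groups; 4 is kept at −78 °C to prevent LiBr loss to an aryne), Li→Cu exchange and addition of phenolate 6 give the heteroleptic Cu(I) ate complex 7, and two-electron oxidation by chloranil generates an aryl–Cu(III)–aryloxide that undergoes C(sp2)–O reductive elimination (the product-forming event of Chan–Lam etherification), so the di-ortho-substituted ether, a difficult case for SNAr or Ullmann coupling, is forged at a carbon defined by C–H acidity; the closest known reactions are the chloranil-mediated oxidative amination of lithium amidocuprates and the Chan–Lam O-arylation of phenols with arylboronic acids, the hindered aryl group disfavours biaryl homocoupling, and the cold cuprate tolerates all three C–Br bonds.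

Step 3
Reactants: 8 1,2-dibromo-3-(5-bromo-2-methoxyphenoxy)-4-(methoxymethoxy)benzene
Product: 10 3,4-dibromo-2-(5-bromo-2-hydroxyphenoxy)phenol (CNP0257329.0), via bis(dibromoboryl) ether 9 (not isolated)
Conditions: BBr3 (4 equiv), CH2Cl2, −78 °C to rt; then H2O, 0 °C
Reagents that add atoms: none
Why: Lewis-acid ether cleavage with BBr3 removes the acetal and the methyl ether in one pot (boron binds each alkyl–O–aryl oxygen, the MOM group is lost as the bromomethyl ether and the methyl by SN2 attack of bromide), the diaryl ether C(sp2)–O bond and the three C–Br bonds are inert, and hydrolysis of aryl borate 9 frees both phenols; no stereocentre is involved.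

**Compound list**
1 | 3,4-dibromophenol | Oc1ccc(Br)c(Br)c1 | starting material
2 | 1,2-dibromo-4-(methoxymethoxy)benzene | COCOc1ccc(Br)c(Br)c1 | intermediate
3 | 5-bromo-2-methoxyphenol | COc1ccc(Br)cc1O | starting material
4 | [2,3-dibromo-6-(methoxymethoxy)phenyl]lithium | COCOc1ccc(Br)c(Br)c1[Li] | intermediate
5 | [2,3-dibromo-6-(methoxymethoxy)phenyl]copper(I) | COCOc1ccc(Br)c(Br)c1[Cu] | intermediate
6 | lithium 5-bromo-2-methoxyphenolate | [Li+].[O-]c1cc(Br)ccc1OC | intermediate
7 | lithium [2,3-dibromo-6-(methoxymethoxy)phenyl](5-bromo-2-methoxyphenolato)cuprate(I) | [Li+].COCOc1ccc(Br)c(Br)c1[Cu-]Oc1cc(Br)ccc1OC | intermediate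
8 | 1,2-dibromo-3-(5-bromo-2-methoxyphenoxy)-4-(methoxymethoxy)benzene | COCOc1ccc(Br)c(Br)c1Oc1cc(Br)ccc1OC | intermediate
9 | 1,2-dibromo-3-[5-bromo-2-(dibromoboryloxy)phenoxy]-4-(dibromoboryloxy)benzene | BrB(Br)Oc1ccc(Br)c(Br)c1Oc1cc(Br)ccc1OB(Br)Br | intermediate
10 | 3,4-dibromo-2-(5-bromo-2-hydroxyphenoxy)phenol | Oc1ccc(Br)cc1Oc1c(O)ccc(Br)c1Br | target

**Step count and risk**
Total step count: 3. Longest linear sequence: 3 (1 → 2 → 8 → 10; 3 is used as purchased).

The route has only three steps, so all three are ranked, most risky first.

Step 2 (the proposed new step). The risks are oxidation of the cuprate to biaryl or to the phenol instead of the ether, attack of free phenolate on chloranil, and LiBr loss from 4 if the temperature rises. The fallback uses known chemistry only; it sets out from 2 and comes back to the route at 10. Compound 2 is lithiated as before (LDA, THF, −78 °C, via 4) and quenched with B(OMe)3 to give dimethyl [2,3-dibromo-6-(methoxymethoxy)phenyl]boronate F1. This is oxidised in the same pot (NaOH, H2O2, 0 °C) to 2,3-dibromo-6-(methoxymethoxy)phenol F2. SNAr of F2 on commercial 4-bromo-2-fluorobenzaldehyde (K2CO3, DMAc, 100 °C; fluoride ortho to the formyl group is displaced, the bromides are not) gives 4-bromo-2-[2,3-dibromo-6-(methoxymethoxy)phenoxy]benzaldehyde F3. Baeyer–Villiger (Dakin-type) oxidation with mCPBA in CH2Cl2 gives 4-bromo-2-[2,3-dibromo-6-(methoxymethoxy)phenoxy]phenyl formate F4, which is methanolysed (K2CO3, MeOH) to 4-bromo-2-[2,3-dibromo-6-(methoxymethoxy)phenoxy]phenol F5. HCl in MeOH at 50 °C then removes the MOM group and delivers 10.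

Step 3. The risks are that the MOM-derived bromomethyl methyl ether and BBr3 alkylate a phenol ring (Friedel–Crafts), or that demethylation is incomplete. The fallback separates the two deprotections by mechanism; it sets out from 8 and comes back at 10. HCl in MeOH at 50 °C removes only the acetal, with methanol trapping the oxocarbenium ion, to give 3,4-dibromo-2-(5-bromo-2-methoxyphenoxy)phenol F6. The methyl ether is then cleaved by SN2 attack of a soft nucleophile (NaSEt, DMF, 110 °C, then aqueous HCl) to give 10.

Step 1. The risk is low: incomplete alkylation, or MOMCl being unavailable. The fallback replaces base-mediated alkylation with acid-promoted transacetalisation: 1 is treated with dimethoxymethane and P2O5 in CHCl3 at rt. It sets out from 1 and comes back at 2 with no new compound (F0).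

**Further compounds**
F1 | step 2 | dimethyl [2,3-dibromo-6-(methoxymethoxy)phenyl]boronate | COCOc1ccc(Br)c(Br)c1B(OC)OC
F2 | step 2 | 2,3-dibromo-6-(methoxymethoxy)phenol | COCOc1ccc(Br)c(Br)c1O
F3 | step 2 | 4-bromo-2-[2,3-dibromo-6-(methoxymethoxy)phenoxy]benzaldehyde | COCOc1ccc(Br)c(Br)c1Oc1cc(Br)ccc1C=O
F4 | step 2 | 4-bromo-2-[2,3-dibromo-6-(methoxymethoxy)phenoxy]phenyl formate | COCOc1ccc(Br)c(Br)c1Oc1cc(Br)ccc1OC=O
F5 | step 2 | 4-bromo-2-[2,3-dibromo-6-(methoxymethoxy)phenoxy]phenol | COCOc1ccc(Br)c(Br)c1Oc1cc(Br)ccc1O
F6 | step 3 | 3,4-dibromo-2-(5-bromo-2-methoxyphenoxy)phenol | Oc1ccc(Br)c(Br)c1Oc1cc(Br)ccc1OC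
F0 | step 1 | none | none
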